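The disconnection removes the quaternary carbon C9 (halimane numbering) from ring B (C5–C10): what remains is a cyclopentenone ring (C5, C6, C7, C8, C10) fused to ring A, with the C1=C10 olefin conjugated to a C8 carbonyl. The key step starts from the CBr2CH3 adduct of this enone, a bicyclic allylic alcohol: a β-oxido carbenoid 1,2-shift moves the alkenyl carbon C10 from C8 to C9 (five- to six-membered ring enlargement), and the resulting dienolate is alkylated at C9 with the complete chiral side chain. It exploits that C9 lies between sp2 C10 and a C8 that can be a carbonyl; one operation gives ring B, the C9 quaternary stereocentre and the fixed Δ1(10) olefin.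

Key step: step 8

Remark: atoms are labelled by halimane numbering (ring A = C1–C5, C10; ring B = C5–C10; side chain C11–C16; C17 on C8; C20 on C9); methyl hydrogen (R)-3-methylglutarate and (S)-glycidol are taken as commercial.

**Step 1**
Reactants: 1 4,4-dimethylcyclohex-2-en-1-one; 2 ethyl 3-iodopropanoate
Product: 4 ethyl 3-[(1R)-2,2-dimethyl-5-oxocyclohexyl]propanoate, via bis(3-ethoxy-3-oxopropyl)zinc 3 (not isolated)
Conditions: 2, Et2Zn, CuI (cat.), 50 °C, volatiles removed; then 1, Cu(OTf)2 (2 mol %), (S,R,R)-BINOL bis(1-phenylethyl)amine phosphoramidite (4 mol %), toluene, −30 °C; aq. NH4Cl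
Reagents that add atoms: none
Why: Cu/phosphoramidite-catalysed asymmetric conjugate addition of an ester-functionalised dialkylzinc (made by I/Zn exchange), in which the ligand controls the face of attack at C5; the ligand enantiomer is the one expected, by analogy with simple cyclohexenones, to give the spatial arrangement that carries the (R) descriptor here because of the gem-dimethyl group.

**Step 2**
Reactants: 4 ethyl 3-[(1R)-2,2-dimethyl-5-oxocyclohexyl]propanoate
Product: 5 (3aS)-7-hydroxy-4,4-dimethyl-2,3,3a,4,5,6-hexahydro-1H-inden-1-one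
Conditions: KOt-Bu (1.2 equiv), THF, 0 °C → rt; then 1 M HCl
Reagents that add atoms: none
Why: Dieckmann-type intramolecular Claisen acylation in which the ketone enolate at C10 attacks the ester (5-exo-trig) and the stabilised diketonate is the thermodynamic sink; C5 is not acidic and no lasting stereocentre is created.

**Step 3**
Reactants: 5 (3aS)-7-hydroxy-4,4-dimethyl-2,3,3a,4,5,6-hexahydro-1H-inden-1-one
Product: 6 (3aS)-4,4-dimethyl-1-oxo-2,3,3a,4,5,6-hexahydro-1H-inden-7-yl trifluoromethanesulfonate
Conditions: Tf2O, 2,6-lutidine, CH2Cl2, −78 °C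
Reagents that add atoms: trifluoromethanesulfonic anhydride, O=S(=O)(OS(=O)(=O)C(F)(F)F)C(F)(F)F
Why: O-sulfonylation of the enol (vinylogous acyl triflate formation), expected at the cyclohexanone oxygen because the enol double bond prefers to be endocyclic to the six-membered and exocyclic to the five-membered ring.

**Step 4**
Reactants: 6 (3aS)-4,4-dimethyl-1-oxo-2,3,3a,4,5,6-hexahydro-1H-inden-7-yl trifluoromethanesulfonate
Product: 7 (3aS)-4,4-dimethyl-2,3,3a,4,5,6-hexahydro-1H-inden-1-one
Conditions: Pd(OAc)2 (5 mol %), PPh3 (10 mol %), HCO2H, n-Bu3N, DMF, 60 °C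
Reagents that add atoms: none
Why: Pd-catalysed formate reduction of an enol triflate (oxidative addition, formate decarboxylation, reductive elimination) replaces OTf by H and leaves the C1=C10 enone in place; no stereocentre is formed.

**Step 5**
Reactants: 8 (3R)-5-methoxy-3-methyl-5-oxopentanoic acid
Product: 9 methyl (3R)-5-hydroxy-3-methylpentanoate
Conditions: BH3·SMe2, THF, −10 °C → rt; MeOH quench; used directly
Reagents that add atoms: none
Why: chemoselective borane reduction of the carboxylic acid (via an acyloxyborane) in the presence of the methyl ester; the stereocentre is not involved.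

**Step 6**
Reactants: 9 methyl (3R)-5-hydroxy-3-methylpentanoate
Product: 10 methyl (3S)-5-iodo-3-methylpentanoate
Conditions: I2, PPh3, imidazole, CH2Cl2, 0 °C → rt
Reagents that add atoms: iodine, II
Why: Appel-type iodination of the primary alcohol by SN2 at CH2; the stereocentre is untouched and its descriptor changes to S only through CIP priority.

**Step 7**
Reactants: 7 (3aS)-4,4-dimethyl-2,3,3a,4,5,6-hexahydro-1H-inden-1-one
Product: 11 (1S,3aS)-1-(1,1-dibromoethyl)-4,4-dimethyl-2,3,3a,4,5,6-hexahydro-1H-inden-1-ol
Conditions: CH3CHBr2, LDA, THF/Et2O, −100 °C; then 7; AcOH quench at −100 °C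
Reagents that add atoms: 1,1-dibromoethane, CC(Br)Br
Why: 1,2-addition of 1,1-dibromoethyllithium to the enone carbonyl; attack is expected from the face of H5, but the configuration of the new carbinol carbon C8 is irrelevant because C8 becomes a carbonyl again in step 8.

**Step 8**
Reactants: 11 (1S,3aS)-1-(1,1-dibromoethyl)-4,4-dimethyl-2,3,3a,4,5,6-hexahydro-1H-inden-1-ol; 10 methyl (3S)-5-iodo-3-methylpentanoate
Product: 14 methyl (3R)-3-methyl-5-[(1S,4aS)-1,5,5-trimethyl-2-oxo-1,2,3,4,4a,5,6,7-octahydronaphthalen-1-yl]pentanoate, via dilithio β-oxido carbenoid 12 (not isolated), via lithium dienolate 13 (not isolated)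
Conditions: n-BuLi (2.05 equiv), THF, −78 → −20 °C; then DMPU, 10 (1.5 equiv), −78 → 0 °C
Reagents that add atoms: none
Why: n-BuLi deprotonates the carbinol and exchanges one bromine to give the β-oxido carbenoid 12, in which the alkenyl carbon C10 shifts from C8 to the carbenoid carbon C9 with loss of LiBr, so that C9 (with its methyl) is inserted between C8 and C10 and the cyclopentane ring (C5, C6, C7, C8, C10) becomes ring B; the shift delivers regiospecifically the extended lithium enolate 13 (O–C8=C9–C10=C1), which is C-alkylated at C9 by iodide 10. The closest known reaction type is the β-oxido carbenoid one-carbon ring enlargement of cyclic ketones with 1,1-dibromoalkyllithiums, combined with in situ alkylation of the enolate that it releases. No ring is closed by cyclisation: ring B arises by a 1,2-shift that enlarges the five-membered ring to the six-membered one. The quaternary stereocentre C9 is set in the alkylation, which should occur by axial attack on the α face of the sofa-shaped dienolate, the face of the axial H5 and opposite to the pucker of C6 and C4, so that the chain enters cis to H5 and the methyl stays equatorial (control by the existing C5 centre); C13 comes unchanged from 10. The step needs migration of C10 rather than C7, which the higher migratory aptitude of the sp2 and more substituted carbon should secure, and α-C- rather than γ- or O-alkylation, which is the normal course for lithium dienolates with a primary iodide in THF/DMPU. Because C9 becomes quaternary, the olefin is locked at C1=C10 and cannot return into conjugation.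

**Step 9**
Reactants: 14 methyl (3R)-3-methyl-5-[(1S,4aS)-1,5,5-trimethyl-2-oxo-1,2,3,4,4a,5,6,7-octahydronaphthalen-1-yl]pentanoate
Product: 15 methyl (3R)-3-methyl-5-[(1R,4aS)-1,5,5-trimethyl-2-methylidene-1,2,3,4,4a,5,6,7-octahydronaphthalen-1-yl]pentanoate
Conditions: Zn, CH2Br2, TiCl4, THF/CH2Cl2, 0 °C → rt
Reagents that add atoms: dibromomethane, BrCBr
Why: Takai–Lombardo methylenation through a zinc/titanium gem-dimetallic reagent, which is non-basic and so tolerates the hindered, enolisable C8 ketone and the methyl ester; no stereocentre is affected.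

**Step 10**
Reactants: 15 methyl (3R)-3-methyl-5-[(1R,4aS)-1,5,5-trimethyl-2-methylidene-1,2,3,4,4a,5,6,7-octahydronaphthalen-1-yl]pentanoate
Product: 16 methyl (3R)-3-methyl-5-[(1R,2R,4aS)-1,2,5,5-tetramethyl-1,2,3,4,4a,5,6,7-octahydronaphthalen-1-yl]pentanoate
Conditions: H2 (1 atm, 1 equiv uptake), PtO2 (5 mol %), EtOAc, rt
Reagents that add atoms: none
Why: heterogeneous catalytic hydrogenation should be chemoselective for the 1,1-disubstituted exocyclic olefin over the hindered trisubstituted C1=C10 olefin, and hydrogen should be delivered to the β face of C8, opposite to the axial C11 chain on C9, so that the C17 methyl ends up equatorial and cis to the chain (8R).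

**Step 11**
Reactants: 16 methyl (3R)-3-methyl-5-[(1R,2R,4aS)-1,2,5,5-tetramethyl-1,2,3,4,4a,5,6,7-octahydronaphthalen-1-yl]pentanoate
Product: 17 (3R)-3-methyl-5-[(1R,2R,4aS)-1,2,5,5-tetramethyl-1,2,3,4,4a,5,6,7-octahydronaphthalen-1-yl]pentanoic acid
Conditions: LiOH·H2O, THF/MeOH/H2O, rt; then 1 M HCl to pH 3
Reagents that add atoms: lithium hydroxide, [Li+].[OH-]
Why: saponification (BAc2 hydrolysis) of the unhindered methyl ester; no stereocentre is α to the carbonyl, so none can epimerise.

**Step 12**
Reactants: 18 (S)-glycidol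
Product: 19 [(2R)-oxiran-2-yl]methyl acetate
Conditions: Ac2O, Et3N, DMAP (cat.), CH2Cl2, 0 °C
Reagents that add atoms: acetic anhydride, CC(=O)OC(C)=O
Why: DMAP-catalysed acetylation of the primary alcohol; the epoxide stereocentre is not touched and its descriptor changes from S to R only through CIP priority.

**Step 13**
Reactants: 17 (3R)-3-methyl-5-[(1R,2R,4aS)-1,2,5,5-tetramethyl-1,2,3,4,4a,5,6,7-octahydronaphthalen-1-yl]pentanoic acid; 19 [(2R)-oxiran-2-yl]methyl acetate
Product: 20 (2S)-3-(acetyloxy)-2-hydroxypropyl (3R)-3-methyl-5-[(1R,2R,4aS)-1,2,5,5-tetramethyl-1,2,3,4,4a,5,6,7-octahydronaphthalen-1-yl]pentanoate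
Conditions: 19 (1.3 equiv), Et4NBr (10 mol %), toluene, 80 °C
Reagents that add atoms: none
Why: ammonium-halide-catalysed ring opening of the terminal epoxide by the carboxylic acid (SN2 at the CH2 terminus) should give the 1-acyl-3-acetyl glycerol with a free secondary hydroxyl; the stereocentre is not a reacting carbon and is retained.

**Compound list**

1 | 4,4-dimethylcyclohex-2-en-1-one | CC1(C)CCC(=O)C=C1 | starting material
2 | ethyl 3-iodopropanoate | CCOC(=O)CCI | starting material
3 | bis(3-ethoxy-3-oxopropyl)zinc | CCOC(=O)CC[Zn]CCC(=O)OCC | intermediate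
4 | ethyl 3-[(1R)-2,2-dimethyl-5-oxocyclohexyl]propanoate | CCOC(=O)CC[C@@H]1CC(=O)CCC1(C)C | intermediate
5 | (3aS)-7-hydroxy-4,4-dimethyl-2,3,3a,4,5,6-hexahydro-1H-inden-1-one (enol tautomer of the bicyclic 1,3-diketone) | O=C1CC[C@@H]2C1=C(O)CCC2(C)C | intermediate
6 | (3aS)-4,4-dimethyl-1-oxo-2,3,3a,4,5,6-hexahydro-1H-inden-7-yl trifluoromethanesulfonate | O=C1CC[C@@H]2C1=C(OS(=O)(=O)C(F)(F)F)CCC2(C)C | intermediate
7 | (3aS)-4,4-dimethyl-2,3,3a,4,5,6-hexahydro-1H-inden-1-one | O=C1CC[C@@H]2C1=CCCC2(C)C | intermediate
8 | (3R)-5-methoxy-3-methyl-5-oxopentanoic acid (methyl hydrogen (R)-3-methylglutarate) | COC(=O)C[C@H](C)CC(=O)O | starting material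
9 | methyl (3R)-5-hydroxy-3-methylpentanoate | COC(=O)C[C@H](C)CCO | intermediate
10 | methyl (3S)-5-iodo-3-methylpentanoate | COC(=O)C[C@H](C)CCI | intermediate
11 | (1S,3aS)-1-(1,1-dibromoethyl)-4,4-dimethyl-2,3,3a,4,5,6-hexahydro-1H-inden-1-ol (expected major C1 epimer; either epimer serves) | CC(Br)(Br)[C@]1(O)CC[C@@H]2C1=CCCC2(C)C | intermediate
12 | lithium (1S,3aS)-1-(1-bromo-1-lithioethyl)-4,4-dimethyl-2,3,3a,4,5,6-hexahydro-1H-inden-1-olate (β-oxido carbenoid; one epimer at the carbenoid carbon drawn) | C[C@](Br)([Li])[C@]1(O[Li])CC[C@@H]2C1=CCCC2(C)C | intermediate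
13 | lithium (4aS)-1,5,5-trimethyl-3,4,4a,5,6,7-hexahydronaphthalen-2-olate | [Li]OC1=C(C)C2=CCCC(C)(C)[C@@H]2CC1 | intermediate
14 | methyl (3R)-3-methyl-5-[(1S,4aS)-1,5,5-trimethyl-2-oxo-1,2,3,4,4a,5,6,7-octahydronaphthalen-1-yl]pentanoate | COC(=O)C[C@H](C)CC[C@@]1(C)C2=CCCC(C)(C)[C@@H]2CCC1=O | intermediate
15 | methyl (3R)-3-methyl-5-[(1R,4aS)-1,5,5-trimethyl-2-methylidene-1,2,3,4,4a,5,6,7-octahydronaphthalen-1-yl]pentanoate | COC(=O)C[C@H](C)CC[C@@]1(C)C2=CCCC(C)(C)[C@@H]2CCC1=C | intermediate
16 | methyl (3R)-3-methyl-5-[(1R,2R,4aS)-1,2,5,5-tetramethyl-1,2,3,4,4a,5,6,7-octahydronaphthalen-1-yl]pentanoate | COC(=O)C[C@H](C)CC[C@@]1(C)C2=CCCC(C)(C)[C@@H]2CC[C@H]1C | intermediate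
17 | (3R)-3-methyl-5-[(1R,2R,4aS)-1,2,5,5-tetramethyl-1,2,3,4,4a,5,6,7-octahydronaphthalen-1-yl]pentanoic acid | OC(=O)C[C@H](C)CC[C@@]1(C)C2=CCCC(C)(C)[C@@H]2CC[C@H]1C | intermediate
18 | (S)-glycidol [(2S)-oxiran-2-ylmethanol] | OC[C@H]1CO1 | starting material
19 | [(2R)-oxiran-2-yl]methyl acetate | CC(=O)OC[C@H]1CO1 | intermediate
20 | (2S)-3-(acetyloxy)-2-hydroxypropyl (3R)-3-methyl-5-[(1R,2R,4aS)-1,2,5,5-tetramethyl-1,2,3,4,4a,5,6,7-octahydronaphthalen-1-yl]pentanoate | CC(=O)OC[C@H](O)COC(=O)C[C@H](C)CC[C@@]1(C)C2=CCCC(C)(C)[C@@H]2CC[C@H]1C | target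

**Step count**

Total: 13 steps. Longest linear sequence: 10 steps (1, 2, 3, 4, 7, 8, 9, 10, 11, 13).

**Steps most likely to fail**

1. Step 8. The alkyl carbon C7 may migrate in competition with C10 in the carbenoid, and C-alkylation of the hindered lithium dienolate in the same flask may be slow or poorly face-selective. The fallback sets out from 7 and comes back at 14. Rh-catalysed 1,4-hydrosilylation of 7 (Et3SiH, RhCl(PPh3)3 cat.) should give the regiodefined silyl enol ether triethyl{[(3aS)-4,4-dimethyl-3,3a,4,5,6,7-hexahydro-2H-inden-1-yl]oxy}silane F1. Ethylidene transfer (CH3CHI2, Et2Zn, CH2Cl2) should give the methyl-substituted siloxycyclopropane across C8–C10 F2. Saegusa–Ito ring expansion (FeCl3, DMF, then NaOAc, MeOH) cleaves the C8–C10 bond without any migratory competition and should give (4aS)-1,5,5-trimethyl-4,4a,5,6,7,8-hexahydronaphthalen-2(3H)-one F3. Deconjugative α-alkylation of its potassium dienolate (KOt-Bu, t-BuOH/THF) with 10 then leads to 14. The facial preference in this alkylation is the same as in step 8, so poor face selectivity is not cured by this fallback.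

2. Step 1. Transmetalation of the internally chelated β-zincio ester may be sluggish and the enantioselectivity may erode. The fallback sets out from 1 and comes back at 4. The same Cu/phosphoramidite conjugate addition with unfunctionalised di(but-3-enyl)zinc should give (3R)-3-(but-3-en-1-yl)-4,4-dimethylcyclohexan-1-one F4. Oxidative cleavage of the terminal olefin (RuCl3 cat., NaIO4) should give 3-[(1R)-2,2-dimethyl-5-oxocyclohexyl]propanoic acid F5, and Fischer esterification (EtOH, H2SO4 cat.) gives 4.

3. Step 10. Hydrogen may be delivered to the wrong face of C8, or the exocyclic double bond may migrate into the ring on the metal surface. The fallback sets out from 15 and comes back at 16. Radical hydrogen-atom-transfer hydrogenation (Mn(dpm)3 cat., PhSiH3, t-BuOOH, i-PrOH, rt) reduces the 1,1-disubstituted olefin through a tertiary C8 radical and should place the C17 methyl in the more stable equatorial position, which is the required configuration. This fallback makes no new compound (F0).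

**Further compounds**

F1 | step 8 | triethyl{[(3aS)-4,4-dimethyl-3,3a,4,5,6,7-hexahydro-2H-inden-1-yl]oxy}silane | CC[Si](CC)(CC)OC1=C2CCCC(C)(C)[C@@H]2CC1
F2 | step 8 | methyl-substituted siloxycyclopropane formed by ethylidene addition across C8–C10 of F1 (one diastereomer drawn; the three cyclopropane centres are lost in the next step) | CC[Si](CC)(CC)O[C@@]12CC[C@H]3C(C)(C)CCC[C@@]13[C@@H]2C
F3 | step 8 | (4aS)-1,5,5-trimethyl-4,4a,5,6,7,8-hexahydronaphthalen-2(3H)-one | CC1=C2CCCC(C)(C)[C@@H]2CCC1=O
F4 | step 1 | (3R)-3-(but-3-en-1-yl)-4,4-dimethylcyclohexan-1-one | C=CCC[C@@H]1CC(=O)CCC1(C)C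
F5 | step 1 | 3-[(1R)-2,2-dimethyl-5-oxocyclohexyl]propanoic acid | OC(=O)CC[C@@H]1CC(=O)CCC1(C)C
F0 | step 10 | none | none
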